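Heavy atoms are numbered along the target SMILES. Removing the ethano bridge C23–C24 (bonds C4–C24 and C22–C23) from the bicyclo[2.2.2]octene leaves ring C2–C3–C4–C5–C21–C22 as a cyclohexa-1,3-diene. Its two sp3 atoms, C5 and C21, hold C6 and C20 on one face. This cis pair is what a disrotatory six-electron closure delivers, so everything rests on bond C5–C21. Heating a (2E,4Z,6E)-trienoate attached to C20 of a glucose-derived, bis-silylated phenyloxolane forms the carbocycle and both stereocentres at once. Methyl vinyl ketone then adds the bridge, its acetyl group becomes the isopropyl group, and the lactone C6–O8 is closed last.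

Key step: step 12

Remark: labels without prefix follow the target SMILES. The sugar atoms map as sugar C1 = C21, C2 = C20, C3 = C9, C4 = C10, C5 = C12, and sugar O2 = O19, O3 = O8, O4 = O11. TBS = tert-butyldimethylsilyl; Bpin = 4,4,5,5-tetramethyl-1,3,2-dioxaborolan-2-yl.

Step 1
Reactants: 1 1,2:5,6-di-O-isopropylidene-α-D-glucofuranose
Product: 2 3-O-TBS-1,2:5,6-di-O-isopropylidene-α-D-glucofuranose
Conditions: TBSCl, imidazole, DMF, 50 °C
Reagents that add atoms: tert-butyldimethylsilyl chloride, CC(C)(C)[Si](C)(C)Cl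
Why: Imidazole-promoted silylation of the only free hydroxyl (sugar O3, later O8) gives a group that survives periodic acid, the Grignard reagent and sulfonylation and falls off by itself in step 5, and no stereocentre is touched.

Step 2
Reactants: 2 3-O-TBS-1,2:5,6-di-O-isopropylidene-α-D-glucofuranose
Product: 3 3-O-TBS-1,2-O-isopropylidene-α-D-xylo-pentodialdo-1,4-furanose
Conditions: H5IO6, EtOAc, rt
Reagents that add atoms: none
Why: Periodic acid first hydrolyses the exocyclic 5,6-dioxolane, which is far more labile than the ring-fused 1,2-acetonide, and then cleaves the freed glycol (Malaprade reaction) to the sugar C5 aldehyde without enolising sugar C4.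

Step 3
Reactants: 3 3-O-TBS-1,2-O-isopropylidene-α-D-xylo-pentodialdo-1,4-furanose + 4 phenylmagnesium bromide
Product: 5 (5S)-3-O-TBS-1,2-O-isopropylidene-5-C-phenyl-α-D-xylofuranose (L-ido series)
Conditions: PhMgBr (Et2O solution), Et2O, −78 → 0 °C; aq NH4Cl
Reagents that add atoms: none
Why: Cram-chelate Grignard addition, in which magnesium bridges the aldehyde oxygen and the furanose ring oxygen, phenyl enters from the face turned away from sugar C3 and its silyloxy group, and the threo (5S) carbinol that becomes C12 after one inversion should predominate.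

Step 4
Reactants: 5 (5S)-3-O-TBS-1,2-O-isopropylidene-5-C-phenyl-α-D-xylofuranose
Product: 6 (5S)-3-O-TBS-1,2-O-isopropylidene-5-O-methanesulfonyl-5-C-phenyl-α-D-xylofuranose
Conditions: Ms2O, pyridine, CH2Cl2, 0 °C
Reagents that add atoms: methanesulfonic anhydride, CS(=O)(=O)OS(C)(=O)=O
Why: Sulfonylation of the secondary benzylic alcohol with retention at carbon, where chloride-free Ms2O rules out benzylic chloride formation and the two flanking C–O bonds keep the mesylate from ionising.

Step 5
Reactants: 6 (5S)-3-O-TBS-1,2-O-isopropylidene-5-O-methanesulfonyl-5-C-phenyl-α-D-xylofuranose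
Product: 8 (2R,3S,4S,5R)-2-(dimethoxymethyl)-5-phenyloxolane-3,4-diol, via open-chain mesylate acetal 7 (not isolated)
Conditions: HCl (1.25 M in MeOH), reflux
Reagents that add atoms: methanol, CO
Why: Acid methanolysis strips the acetonide and the silyl ether and opens the furanose to acyclic acetal 7, whose sugar O2–H displaces the benzylic mesylate by 5-exo-tet SN2 attack (the sulfonate-to-2,5-anhydro ring transposition of pentofuranoses), so that C12 is inverted from S to R and phenyl ends trans to the neighbouring hydroxyl, the arrangement also preferred should some ionisation intervene.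

Step 6
Reactants: 8 (2R,3S,4S,5R)-2-(dimethoxymethyl)-5-phenyloxolane-3,4-diol
Product: 9 (2R,3S,4S,5R)-3,4-dihydroxy-5-phenyloxolane-2-carbaldehyde
Conditions: TFA/H2O 4:1, 0 °C → rt; azeotropic drying with PhMe
Reagents that add atoms: water, O
Why: Specific-acid acetal hydrolysis run while no acid-labile group is present, so that the inductively deactivated α-alkoxy acetal can be forced, and acid, unlike base, neither epimerises C20 nor eliminates O8.

Step 7
Reactants: 9 (2R,3S,4S,5R)-3,4-dihydroxy-5-phenyloxolane-2-carbaldehyde + 10 2-(dichloromethyl)-4,4,5,5-tetramethyl-1,3,2-dioxaborolane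
Product: 11 (2S,3S,4S,5R)-2-[(E)-2-(Bpin)ethenyl]-5-phenyloxolane-3,4-diol
Conditions: CrCl2 (excess), LiI, THF, rt
Reagents that add atoms: none
Why: Takai–Utimoto olefination in its boron variant, in which CrCl2 reduces the iodide-activated gem-dihalide to a gem-dichromium species that adds to the aldehyde and eliminates to the E-alkenylboronate (C21=C22), a reagent so weakly basic that C20 keeps its configuration and free hydroxyls are tolerated when it is used in excess.

Step 8
Reactants: 11 (2S,3S,4S,5R)-2-[(E)-2-(Bpin)ethenyl]-5-phenyloxolane-3,4-diol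
Product: 12 (2S,3R,4R,5R)-3,4-bis(TBSO)-2-[(E)-2-(Bpin)ethenyl]-5-phenyloxolane
Conditions: TBSOTf, 2,6-lutidine, CH2Cl2, 0 °C → rt
Reagents that add atoms: tert-butyldimethylsilyl triflate, CC(C)(C)[Si](C)(C)OS(=O)(=O)C(F)(F)F
Why: Silyl triflate silylation caps both hindered secondary alcohols while the alkenyl pinacolboronate stays inert, and the silyloxy group on C9, cis to the side chain, is the steric element used in step 12.

Step 9
Reactants: 13 but-2-yn-1-ol
Product: 15 (Z)-3-iodobut-2-en-1-ol, via cyclic vinylalanate 14 (not isolated)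
Conditions: NaAlH2(OCH2CH2OMe)2, Et2O, 0 °C → rt; then I2, THF, −78 → 0 °C
Reagents that add atoms: iodine, [I][I]
Why: Hydroxyl-directed trans-hydroalumination of the propargylic alcohol places aluminium on the distal alkyne carbon inside a five-membered alanate, and iodinolysis with retention gives the vinyl iodide with iodine cis to CH2OH, which fixes the Z geometry of C2=C3 and brings in methyl C1.

Step 10
Reactants: 15 (Z)-3-iodobut-2-en-1-ol + 16 ethyl (triphenylphosphoranylidene)acetate
Product: 18 ethyl (2E,4Z)-5-iodohexa-2,4-dienoate, via (Z)-3-iodobut-2-enal 17 (not isolated)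
Conditions: activated MnO2, CH2Cl2, rt, dark
Reagents that add atoms: none
Why: Tandem allylic oxidation and Wittig olefination, in which the isomerisation-prone iodoenal is trapped as it forms by the stabilised ylide, giving the E-enoate (C4=C5) and leaving the Z-iodoalkene untouched.

Step 11
Reactants: 12 (2S,3R,4R,5R)-3,4-bis(TBSO)-2-[(E)-2-(Bpin)ethenyl]-5-phenyloxolane + 18 ethyl (2E,4Z)-5-iodohexa-2,4-dienoate
Product: 19 ethyl (2E,4Z,6E)-7-[(2S,3R,4R,5R)-3,4-bis(TBSO)-5-phenyloxolan-2-yl]-5-methylhepta-2,4,6-trienoate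
Conditions: PdCl2(dppf) (5 mol %), K3PO4 (3 M aq), THF, rt, degassed, dark
Reagents that add atoms: none
Why: Suzuki–Miyaura coupling (bond C22–C2), in which oxidative addition of the alkenyl iodide to zerovalent palladium, transmetallation and reductive elimination all run with retention, so the E and Z geometries of the partners are carried into the E,Z,E-triene at a temperature far below that of ring closure.

Step 12
Reactants: 19 ethyl (2E,4Z,6E)-7-[(2S,3R,4R,5R)-3,4-bis(TBSO)-5-phenyloxolan-2-yl]-5-methylhepta-2,4,6-trienoate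
Product: 20 ethyl (1S,6R)-6-[(2S,3R,4R,5R)-3,4-bis(TBSO)-5-phenyloxolan-2-yl]-4-methylcyclohexa-2,4-diene-1-carboxylate
Conditions: PhMe (0.01 M, degassed), BHT (10 mol %), sealed tube, 115 °C, dark; chromatography
Reagents that add atoms: none
Why: The helical s-cis,s-cis conformer of 19 undergoes a thermal suprafacial six-electron electrocyclisation that forms only the σ bond C5–C21, the established behaviour of (E,Z,E)-1,6-disubstituted hexa-1,3,5-trienes, which give cis-5,6-disubstituted cyclohexa-1,3-dienes. The single ring closed is the six-membered carbocycle C2–C3–C4–C5–C21–C22, in the disrotatory 6π mode. Orbital symmetry together with the two E termini turns C6 and C20 outward in the same sense, so their cis relationship on C5 and C21 is not open to choice. The absolute sense is relayed from C20: in the staggered transition state the C20–C9 bond, thickened by the cis silyloxy group on C9, lies anti to the incoming C5, the small H20 faces the ester-bearing terminus, and O19 with its phenyl-bearing carbon sits over C21=C22 (inside-alkoxy arrangement), which leads to 5S,21R. The step therefore needs torquoselectivity between two disrotatory senses, expected to be useful but incomplete, with the minor diastereomer removed by chromatography. Neutral, oxygen-free, dilute conditions spare the acidic allylic H5 and suppress aromatisation and dimerisation, while the E geometry at C21=C22 and the trans placing of C1 and C4 shut off 1,7- and 1,5-hydrogen shifts.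

Step 13
Reactants: 20 ethyl (1S,6R)-6-[(2S,3R,4R,5R)-3,4-bis(TBSO)-5-phenyloxolan-2-yl]-4-methylcyclohexa-2,4-diene-1-carboxylate + 21 methyl vinyl ketone
Product: 22 ethyl 7-acetyl-5-methyl-3-[(2S,3R,4R,5R)-3,4-bis(TBSO)-5-phenyloxolan-2-yl]bicyclo[2.2.2]oct-5-ene-2-carboxylate (ester, oxolane and acetyl all syn to C2=C3; C4, C5, C21, C22, C24 as in 26)
Conditions: Me2AlCl (40 mol %), CH2Cl2, −78 → −30 °C
Reagents that add atoms: none
Why: Lewis-acid-catalysed Diels–Alder reaction in which the locked s-cis diene C4=C3–C2=C22 is attacked on the face bearing H5 and H21, the C2 methyl makes C22 the larger-coefficient terminus so that the CH2 of 21 bonds there (para orientation, bonds C22–C23 and C4–C24), and the endo rule puts the acetyl group syn to the new C2=C3 bond, which together set C4, C22 and C24.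

Step 14
Reactants: 22 acetyl bicyclooctene ester
Product: 23 ethyl 5-methyl-7-(prop-1-en-2-yl)-3-[(2S,3R,4R,5R)-3,4-bis(TBSO)-5-phenyloxolan-2-yl]bicyclo[2.2.2]oct-5-ene-2-carboxylate (stereocentres as in 22)
Conditions: Zn, CH2Br2, TiCl4, THF (reagent pre-formed), then 22, CH2Cl2, 0 °C → rt
Reagents that add atoms: dibromomethane, BrCBr
Why: Takai–Lombardo methylenation, whose non-basic gem-dizinc/titanium reagent converts the methyl ketone into the 1,1-disubstituted alkene without enolising C24 and ignores the ethyl ester, the silyl ethers and the ring alkene.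

Step 15
Reactants: 23 isopropenyl bicyclooctene ester
Product: 24 ethyl (1R,2S,3R,4R,7R)-5-methyl-7-(propan-2-yl)-3-[(2S,3R,4R,5R)-3,4-bis(TBSO)-5-phenyloxolan-2-yl]bicyclo[2.2.2]oct-5-ene-2-carboxylate
Conditions: H2 (1 atm), RhCl(PPh3)3 (10 mol %), PhH/EtOH 1:1, rt
Reagents that add atoms: none
Why: Homogeneous hydrogenation with RhCl(PPh3)3 discriminates by substitution, saturating the 1,1-disubstituted isopropenyl group (as in the selective reduction of carvone) while the trisubstituted C2=C3 bond and the benzylic C12–O19 bond are untouched, and no stereocentre is created.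

Step 16
Reactants: 24 isopropyl bicyclooctene ester
Product: 26 target CNP0249919.1, via dihydroxy ester 25 (not isolated)
Conditions: HF·pyridine, THF/pyridine, 0 °C → rt; then PPTS (20 mol %), PhMe, 80 °C
Reagents that add atoms: none
Why: Fluoride desilylation followed by mildly acid-catalysed 6-exo-trig lactonisation, in which O8–H and C6 are held together on the same side of the C5–C21 bridge whereas O11–H on the opposite oxolane face cannot reach the ester, so only the δ-lactone forms, PPTS is too weak to protonate C2=C3, and no stereocentre is touched.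

Compound list
1 | 1,2:5,6-di-O-isopropylidene-α-D-glucofuranose | CC1(C)OC[C@@H](O1)[C@H]2O[C@@H]3OC(C)(C)O[C@@H]3[C@H]2O | starting material
2 | 3-O-TBS-1,2:5,6-di-O-isopropylidene-α-D-glucofuranose | CC1(C)OC[C@@H](O1)[C@H]2O[C@@H]3OC(C)(C)O[C@@H]3[C@H]2O[Si](C)(C)C(C)(C)C | intermediate
3 | 3-O-TBS-1,2-O-isopropylidene-α-D-xylo-pentodialdo-1,4-furanose | O=C[C@H]1O[C@@H]2OC(C)(C)O[C@@H]2[C@H]1O[Si](C)(C)C(C)(C)C | intermediate
4 | phenylmagnesium bromide | Br[Mg]c1ccccc1 | starting material
5 | (5S)-3-O-TBS-1,2-O-isopropylidene-5-C-phenyl-α-D-xylofuranose | O[C@@H](c1ccccc1)[C@H]2O[C@@H]3OC(C)(C)O[C@@H]3[C@H]2O[Si](C)(C)C(C)(C)C | intermediate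
6 | (5S)-3-O-TBS-1,2-O-isopropylidene-5-O-methanesulfonyl-5-C-phenyl-α-D-xylofuranose | CS(=O)(=O)O[C@@H](c1ccccc1)[C@H]2O[C@@H]3OC(C)(C)O[C@@H]3[C@H]2O[Si](C)(C)C(C)(C)C | intermediate
7 | (5S)-5-O-methanesulfonyl-5-C-phenyl-D-xylose dimethyl acetal, open chain, formed in the flask | COC(OC)[C@H](O)[C@@H](O)[C@H](O)[C@@H](OS(C)(=O)=O)c1ccccc1 | intermediate
8 | (2R,3S,4S,5R)-2-(dimethoxymethyl)-5-phenyloxolane-3,4-diol | COC(OC)[C@@H]1O[C@H](c2ccccc2)[C@@H](O)[C@@H]1O | intermediate
9 | (2R,3S,4S,5R)-3,4-dihydroxy-5-phenyloxolane-2-carbaldehyde | O=C[C@@H]1O[C@H](c2ccccc2)[C@@H](O)[C@@H]1O | intermediate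
10 | 2-(dichloromethyl)-4,4,5,5-tetramethyl-1,3,2-dioxaborolane | CC1(C)OB(C(Cl)Cl)OC1(C)C | starting material
11 | (2S,3S,4S,5R)-2-[(E)-2-(Bpin)ethenyl]-5-phenyloxolane-3,4-diol | CC1(C)OB(/C=C/[C@@H]2O[C@H](c3ccccc3)[C@@H](O)[C@@H]2O)OC1(C)C | intermediate
12 | (2S,3R,4R,5R)-3,4-bis(TBSO)-2-[(E)-2-(Bpin)ethenyl]-5-phenyloxolane | CC1(C)OB(/C=C/[C@@H]2O[C@H](c3ccccc3)[C@@H](O[Si](C)(C)C(C)(C)C)[C@@H]2O[Si](C)(C)C(C)(C)C)OC1(C)C | intermediate
13 | but-2-yn-1-ol | CC#CCO | starting material
14 | sodium 2,2-bis(2-methoxyethoxy)-3-methyl-2,5-dihydro-1,2-oxaaluminol-2-uide, formed in the flask | CC1=CCO[Al-]1(OCCOC)OCCOC.[Na+] | intermediate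
15 | (Z)-3-iodobut-2-en-1-ol | I/C(C)=C\CO | intermediate
16 | ethyl (triphenylphosphoranylidene)acetate | CCOC(=O)C=P(c1ccccc1)(c1ccccc1)c1ccccc1 | starting material
17 | (Z)-3-iodobut-2-enal, formed in the flask | I/C(C)=C\C=O | intermediate
18 | ethyl (2E,4Z)-5-iodohexa-2,4-dienoate | CCOC(=O)/C=C/C=C(/C)I | intermediate
19 | ethyl (2E,4Z,6E)-7-[(2S,3R,4R,5R)-3,4-bis(TBSO)-5-phenyloxolan-2-yl]-5-methylhepta-2,4,6-trienoate | CCOC(=O)/C=C/C=C(/C)\C=C\[C@@H]1O[C@H](c2ccccc2)[C@@H](O[Si](C)(C)C(C)(C)C)[C@@H]1O[Si](C)(C)C(C)(C)C | intermediate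
20 | ethyl (1S,6R)-6-[(2S,3R,4R,5R)-3,4-bis(TBSO)-5-phenyloxolan-2-yl]-4-methylcyclohexa-2,4-diene-1-carboxylate | CC1=C[C@@H]([C@@H]2O[C@H](c3ccccc3)[C@@H](O[Si](C)(C)C(C)(C)C)[C@@H]2O[Si](C)(C)C(C)(C)C)[C@@H](C(=O)OCC)C=C1 | intermediate
21 | methyl vinyl ketone (but-3-en-2-one) | CC(=O)C=C | starting material
22 | ethyl 7-acetyl-5-methyl-3-[bis(TBSO)phenyloxolanyl]bicyclo[2.2.2]oct-5-ene-2-carboxylate, ester, oxolane and acetyl syn to C2=C3 | CC1=C[C@@H]2[C@H](C(=O)OCC)[C@H]([C@@H]3O[C@H](c4ccccc4)[C@@H](O[Si](C)(C)C(C)(C)C)[C@@H]3O[Si](C)(C)C(C)(C)C)[C@H]1C[C@@H]2C(C)=O | intermediate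
23 | ethyl 5-methyl-7-(prop-1-en-2-yl)-3-[bis(TBSO)phenyloxolanyl]bicyclo[2.2.2]oct-5-ene-2-carboxylate, stereocentres as in 22 | CC1=C[C@@H]2[C@H](C(=O)OCC)[C@H]([C@@H]3O[C@H](c4ccccc4)[C@@H](O[Si](C)(C)C(C)(C)C)[C@@H]3O[Si](C)(C)C(C)(C)C)[C@H]1C[C@@H]2C(C)=C | intermediate
24 | ethyl (1R,2S,3R,4R,7R)-5-methyl-7-(propan-2-yl)-3-[(2S,3R,4R,5R)-3,4-bis(TBSO)-5-phenyloxolan-2-yl]bicyclo[2.2.2]oct-5-ene-2-carboxylate | CC1=C[C@@H]2[C@H](C(=O)OCC)[C@H]([C@@H]3O[C@H](c4ccccc4)[C@@H](O[Si](C)(C)C(C)(C)C)[C@@H]3O[Si](C)(C)C(C)(C)C)[C@H]1C[C@@H]2C(C)C | intermediate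
25 | dihydroxy ester from 24 (both silyl groups removed), formed in the flask | CC1=C[C@@H]2[C@H](C(=O)OCC)[C@H]([C@@H]3O[C@H](c4ccccc4)[C@@H](O)[C@@H]3O)[C@H]1C[C@@H]2C(C)C | intermediate
26 | CNP0249919.1, configuration 4R,5S,9S,10R,12R,20S,21R,22R,24R in SMILES numbering | CC1=C[C@@H]2[C@@H]3C(=O)O[C@H]4[C@H](O)[C@@H](c5ccccc5)O[C@H]4[C@@H]3[C@H]1C[C@@H]2C(C)C | target

Total step count: 16. Longest linear sequence: 14 (steps 1–8, then 11–16). The iodide arm takes steps 9 and 10.

Steps most likely to fail

1. Step 12. The two disrotatory senses may be told apart too weakly, because C20 steers the closure only through a rotamer preference. Long heating may also let oxidation to the arene compete.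
 - The fallback gives up the electrocyclic construction and assembles the bicyclooctene in one intermolecular Diels–Alder reaction. It sets out from 9.
 - Wittig olefination with 16 in methanol at 0 °C, a medium in which α-alkoxy aldehydes give mainly the cis-enoate, should furnish ethyl (Z)-3-[(2S,3S,4S,5R)-3,4-dihydroxy-5-phenyloxolan-2-yl]prop-2-enoate F1.
 - PPTS in warm toluene closes O8 onto the ester to give (+)-altholactone F2.
 - Heating F2 with commercial (R)-α-phellandrene (CC1=CC[C@H](C(C)C)C=C1), neat with BHT in a sealed tube or under high pressure, joins C21–C22 and C5–C4.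
 - The diene should react anti to its isopropyl group and the lactone on the face away from the oxolane, through the endo transition state. The route is re-entered at 26.

2. Step 13. Addition to the crowded diene may be sluggish, with erosion of regio- and endo-selectivity. The Lewis acid may also induce double-bond migration and aromatisation.
 - The fallback changes the substrate class by tying back the two substituents first and dispensing with the Lewis acid. It sets out from 20.
 - HF·pyridine followed by PPTS in toluene should give the tricyclic lactone-fused cyclohexadiene F3 (C6–O8 closed, O11–H free). Its convex face is open.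
 - Uncatalysed cycloaddition with 21 under high pressure at or slightly above room temperature should give the acetyl lactone F4.
 - Methylenation with excess Zn/CH2Br2/TiCl4, which spares lactones, should give the isopropenyl lactone F5.
 - Hydrogenation over RhCl(PPh3)3 brings the sequence back at 26.

3. Step 7. The gem-dichromium reagent may be quenched by the two free hydroxyls or by hydrate water held by the aldehyde, which would leave conversion low.
 - The fallback protects first and reaches the boronate through an alkyne. It sets out from 8.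
 - TBSCl, imidazole and DMAP in warm DMF should give the bis-silylated dimethyl acetal F6.
 - TESOTf and 2,6-lutidine in CH2Cl2 at 0 °C, followed by water, cleave the acetal without acid and should give (2R,3R,4R,5R)-3,4-bis(TBSO)-5-phenyloxolane-2-carbaldehyde F7.
 - Ohira–Bestmann homologation (dimethyl 1-diazo-2-oxopropylphosphonate, K2CO3, MeOH, 0 °C) should give the terminal alkyne F8.
 - Syn-hydroboration with pinacolborane catalysed by Cp2ZrHCl delivers the E-alkenylboronate. The route is rejoined at 12.

Further compounds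
F1 | step 12 | ethyl (Z)-3-[(2S,3S,4S,5R)-3,4-dihydroxy-5-phenyloxolan-2-yl]prop-2-enoate | CCOC(=O)/C=C\[C@@H]1O[C@H](c2ccccc2)[C@@H](O)[C@@H]1O
F2 | step 12 | (+)-altholactone, (2R,3R,3aS,7aS)-3-hydroxy-2-phenyl-2,3,3a,7a-tetrahydro-5H-furo[3,2-b]pyran-5-one | O=C1C=C[C@@H]2O[C@H](c3ccccc3)[C@@H](O)[C@@H]2O1
F3 | step 13 | lactone-fused cyclohexadiene (C6–O8 closed, O11–H free, 5S,21R) | CC1=C[C@@H]2[C@H](C=C1)C(=O)O[C@H]3[C@H](O)[C@@H](c4ccccc4)O[C@H]32
F4 | step 13 | acetyl lactone (26 with acetyl in place of isopropyl on C24) | CC1=C[C@@H]2[C@@H]3C(=O)O[C@H]4[C@H](O)[C@@H](c5ccccc5)O[C@H]4[C@@H]3[C@H]1C[C@@H]2C(C)=O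
F5 | step 13 | isopropenyl lactone (26 with prop-1-en-2-yl on C24) | CC1=C[C@@H]2[C@@H]3C(=O)O[C@H]4[C@H](O)[C@@H](c5ccccc5)O[C@H]4[C@@H]3[C@H]1C[C@@H]2C(C)=C
F6 | step 7 | (2R,3R,4R,5R)-3,4-bis(TBSO)-2-(dimethoxymethyl)-5-phenyloxolane | COC(OC)[C@@H]1O[C@H](c2ccccc2)[C@@H](O[Si](C)(C)C(C)(C)C)[C@@H]1O[Si](C)(C)C(C)(C)C
F7 | step 7 | (2R,3R,4R,5R)-3,4-bis(TBSO)-5-phenyloxolane-2-carbaldehyde | O=C[C@@H]1O[C@H](c2ccccc2)[C@@H](O[Si](C)(C)C(C)(C)C)[C@@H]1O[Si](C)(C)C(C)(C)C
F8 | step 7 | (2S,3R,4R,5R)-3,4-bis(TBSO)-2-ethynyl-5-phenyloxolane | C#C[C@@H]1O[C@H](c2ccccc2)[C@@H](O[Si](C)(C)C(C)(C)C)[C@@H]1O[Si](C)(C)C(C)(C)C
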